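A direct plan would open allyl (2R,3S)-3-phenylglycidate A1 at the benzylic carbon with 3,5-bis(benzyloxy)phenol A2, acylate the freed hydroxyl, release the acid A3, close ring C by Friedel–Crafts acylation to the dibenzyl ether A4 and hydrogenolyse the benzyl groups. Its weakest steps would be:
(a) the Friedel–Crafts closure, since under the acidic anhydride the benzylic aryl ether of A3 could ionise or eliminate and the triply activated ring could be acylated by the reagent;
(b) the ester exchange on the glycidate (saponification, re-alkylation, later deallylation), three operations that would add no complexity;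
(c) the hydrogenolysis, since the benzylic C2–O1 bond and the aryl ketone of A4 could also be reduced.

The new route would build ring A last. Ring A with the C4 carbonyl is an acylphloroglucinol, that is, a folded tetraketide. The chain C4–C4a–C8a–C8–C7–C6–C5 is therefore assembled with C5 and C7 masked as a 1,3-dioxin-4-one, and with ring C already closed as a 3-acyloxy-2-phenyl-2,3-dihydropyran-4-one that carries both stereocentres and the ester. Heating alone should release an acylketene that folds onto C4a (new bond C4a–C5) and aromatises to the free 5,7-dihydroxy ring. No arene is acylated, no phenol or carboxyl group is ever protected, and nothing has to be hydrogenolysed.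

Key step: step 5

Remark: from compound 5 onward, positions are given in flavanone numbering (O1, C2, C3, C4, C4a, C5 to C8, C8a), also for open-chain and monocyclic precursors.

Step 1
Reactants: 1 2,2,6-trimethyl-4H-1,3-dioxin-4-one; 2 acetyl chloride
Product: 3 2,2-dimethyl-6-(2-oxopropyl)-4H-1,3-dioxin-4-one
Conditions: 1 (2.0 equiv), LiN(SiMe3)2 (2.0 equiv), THF, −78 °C; then 2 (1.0 equiv), −78 °C; aq. NH4Cl
Reagents that add atoms: none
Why: γ-Deprotonation of the dioxinone gives a lithium dienolate that should undergo Claisen-type C-acylation at its terminal carbon by acetyl chloride, the second equivalent of dienolate absorbing the more acidic keto-dioxinone as it forms, and no stereocentre is involved.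

Step 2
Reactants: 3 2,2-dimethyl-6-(2-oxopropyl)-4H-1,3-dioxin-4-one; 4 methyl (2R,3S)-3-phenyloxirane-2-carboxylate
Product: 5 2,2-dimethyl-6-{2,4-dioxo-4-[(2R,3S)-3-phenyloxiran-2-yl]butyl}-4H-1,3-dioxin-4-one
Conditions: 3 (2.0 equiv), LiN(iPr)2 (4.1 equiv), THF, −78 °C; then 4 (1.0 equiv), −78 to −40 °C; aq. NH4Cl at −78 °C; crude 5 taken on directly
Reagents that add atoms: none
Why: Double deprotonation of 3 places the most reactive carbanion on the terminal methyl group, which should attack the α-oxygen-activated ester carbonyl of 4 faster than its epoxide at low temperature (Claisen acylation of a 1,3-dicarbonyl dianion by an ester), leaving the trans-epoxide and both of its stereocentres untouched.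

Step 3
Reactants: 5 2,2-dimethyl-6-{2,4-dioxo-4-[(2R,3S)-3-phenyloxiran-2-yl]butyl}-4H-1,3-dioxin-4-one
Product: 6 (2R,3R)-6-[(2,2-dimethyl-4-oxo-4H-1,3-dioxin-6-yl)methyl]-3-hydroxy-2-phenyl-2,3-dihydro-4H-pyran-4-one
Conditions: camphorsulfonic acid (0.1 equiv), CH2Cl2 (0.05 M), 0 °C to rt
Reagents that add atoms: none
Why: Acid-catalysed intramolecular 6-endo epoxide opening by the C8a enol oxygen of the 1,3-diketone at the benzylic carbon (the reaction type that closes 2'-hydroxychalcone epoxides to trans-dihydroflavonols) should close ring C with inversion at C2 (S to R) while C3 keeps its oxygen and its R configuration, the α-keto carbon being deactivated towards the competing 5-exo attack.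

Step 4
Reactants: 6 (2R,3R)-6-[(2,2-dimethyl-4-oxo-4H-1,3-dioxin-6-yl)methyl]-3-hydroxy-2-phenyl-2,3-dihydro-4H-pyran-4-one; 7 (2S)-2-methylbutanoic acid
Product: 8 (2R,3R)-6-[(2,2-dimethyl-4-oxo-4H-1,3-dioxin-6-yl)methyl]-4-oxo-2-phenyl-3,4-dihydro-2H-pyran-3-yl (2S)-2-methylbutanoate
Conditions: 7 (1.3 equiv), DCC (1.3 equiv), DMAP (0.1 equiv), CH2Cl2, 0 °C to rt
Reagents that add atoms: none
Why: Steglich esterification of the only hydroxyl group, with catalytic DMAP and no further base, should acylate O3 without epimerising C3 or the α-centre of the acid and without touching the dioxinone.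

Step 5
Reactants: 8 (2R,3R)-6-[(2,2-dimethyl-4-oxo-4H-1,3-dioxin-6-yl)methyl]-4-oxo-2-phenyl-3,4-dihydro-2H-pyran-3-yl (2S)-2-methylbutanoate
Product: 12 (2R,3R)-5,7-dihydroxy-4-oxo-2-phenylchroman-3-yl (2S)-2-methylbutanoate, via acylketene 9 (not isolated), via dienylketene enol 10 (not isolated), via cyclohexadienone 11 (not isolated)
Conditions: toluene (0.005 M), 4 Å molecular sieves, 110 °C, slow N2 sweep to carry off acetone
Reagents that add atoms: none
Why: Proposed new method: at 110 °C the 1,3-dioxin-4-one should lose acetone by retro-[4+2] cycloaddition to give acylketene 9, whose C7 carbonyl enolises towards the doubly activated C8 methylene to dienylketene 10, in which C4a=C8a, C8=C7 and the ketene C6=C5 make up a hexatriene that closes by thermal 6π-electrocyclisation (new bond C4a–C5) to cyclohexadienone 11, which tautomerises by loss of the C4a hydrogen to the aromatic 5,7-diol 12; a stepwise variant, attack of the enol-ether carbon C4a on the ketene carbon followed by proton transfer, would end in the same product. The closest known reaction types are the thermal release and capture of acylketenes from dioxinones, the dienylketene electrocyclisation that completes the Danheiser benzannulation, and the Claisen-type folding of 3,5,7-triketo esters to acylphloroglucinols, none of which has been used to close a phloroglucinol ring onto a dihydropyranone. Ring A closes as a six-membered carbocycle in a disrotatory 6π mode, the ketene C=C ending inside the new ring and its C=O outside as the C5 oxygen. No stereocentre is formed: C2, C3 and the centre of the acyl group come unchanged from 8, because the medium is neutral and aprotic, so that neither enolisation at C3 nor β-elimination of O1 is triggered. The step needs C-acylation at C4a in preference to the other folds of a tetraketide, and the substrate secures it: O1 is already alkylated by C2, so no 2-pyranone can form through oxygen; the C4 carbonyl is locked in ring C and cannot take part in an aldol closure; and 8 has no hydroxyl group to capture the ketene, while high dilution and sieves hold back dimerisation, hydration and acylation of the product phenols.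

**Compound list**

1 | 2,2,6-trimethyl-4H-1,3-dioxin-4-one | CC1=CC(=O)OC(C)(C)O1 | starting material
2 | acetyl chloride | CC(=O)Cl | starting material
3 | 2,2-dimethyl-6-(2-oxopropyl)-4H-1,3-dioxin-4-one | CC(=O)CC1=CC(=O)OC(C)(C)O1 | intermediate
4 | methyl (2R,3S)-3-phenyloxirane-2-carboxylate (methyl trans-3-phenylglycidate) | COC(=O)[C@@H]1O[C@H]1c1ccccc1 | starting material
5 | 2,2-dimethyl-6-{2,4-dioxo-4-[(2R,3S)-3-phenyloxiran-2-yl]butyl}-4H-1,3-dioxin-4-one | O=C(CC(=O)CC1=CC(=O)OC(C)(C)O1)[C@@H]1O[C@H]1c1ccccc1 | intermediate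
6 | (2R,3R)-6-[(2,2-dimethyl-4-oxo-4H-1,3-dioxin-6-yl)methyl]-3-hydroxy-2-phenyl-2,3-dihydro-4H-pyran-4-one | O[C@H]1C(=O)C=C(CC2=CC(=O)OC(C)(C)O2)O[C@@H]1c1ccccc1 | intermediate
7 | (2S)-2-methylbutanoic acid | CC[C@H](C)C(=O)O | starting material
8 | (2R,3R)-6-[(2,2-dimethyl-4-oxo-4H-1,3-dioxin-6-yl)methyl]-4-oxo-2-phenyl-3,4-dihydro-2H-pyran-3-yl (2S)-2-methylbutanoate | CC[C@H](C)C(=O)O[C@H]1C(=O)C=C(CC2=CC(=O)OC(C)(C)O2)O[C@@H]1c1ccccc1 | intermediate
9 | (2R,3R)-6-(2,4-dioxobut-3-en-1-yl)-4-oxo-2-phenyl-3,4-dihydro-2H-pyran-3-yl (2S)-2-methylbutanoate (acylketene) | CC[C@H](C)C(=O)O[C@H]1C(=O)C=C(CC(=O)C=C=O)O[C@@H]1c1ccccc1 | intermediate (not isolated)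
10 | (2R,3R)-6-[(1E)-2-hydroxy-4-oxobuta-1,3-dien-1-yl]-4-oxo-2-phenyl-3,4-dihydro-2H-pyran-3-yl (2S)-2-methylbutanoate (dienylketene enol) | CC[C@H](C)C(=O)O[C@H]1C(=O)C=C(/C=C(/O)C=C=O)O[C@@H]1c1ccccc1 | intermediate (not isolated)
11 | (2R,3R)-7-hydroxy-4,5-dioxo-2-phenyl-3,4,4a,5-tetrahydro-2H-chromen-3-yl (2S)-2-methylbutanoate (C4a epimers) | CC[C@H](C)C(=O)O[C@H]1C(=O)C2C(=O)C=C(O)C=C2O[C@@H]1c1ccccc1 | intermediate (not isolated)
12 | (2R,3R)-5,7-dihydroxy-4-oxo-2-phenylchroman-3-yl (2S)-2-methylbutanoate | CC[C@H](C)C(=O)O[C@H]1C(=O)c2c(O)cc(O)cc2O[C@@H]1c1ccccc1 | target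

Total step count: 5. Longest linear sequence: 5 steps (1 → 3 → 5 → 6 → 8 → 12).

**Steps most likely to fail**

1. Step 5 (proposed new method). The acylketene may not close onto C4a and may instead dimerise, be hydrated and decarboxylated by traces of water, or acylate phenol already formed. The fallback uses known chemistry, sets out from 6 and returns at 12. Heating 6 in toluene with methanol should trap the ketene as methyl 4-[(2R,3R)-3-hydroxy-4-oxo-2-phenyl-3,4-dihydro-2H-pyran-6-yl]-3-oxobutanoate F1. Mg(OMe)2 in methanol under argon should then bring about the Claisen-type cyclisation known for 3,5,7-triketo esters, the C8 dienolate attacking the ester through C4a, to give (2R,3R)-3,5,7-trihydroxy-2-phenylchroman-4-one F2. Selective silylation of the 7-hydroxyl (TBSCl, imidazole) would give (2R,3R)-7-[(tert-butyldimethylsilyl)oxy]-3,5-dihydroxy-2-phenylchroman-4-one F3. Steglich esterification of O3 with 7, the chelated 5-hydroxyl staying free, would give (2R,3R)-7-[(tert-butyldimethylsilyl)oxy]-5-hydroxy-4-oxo-2-phenylchroman-3-yl (2S)-2-methylbutanoate F4, and desilylation with HF·pyridine would give 12.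

2. Step 3. Ring closure may go astray through attack at the α-keto carbon (five-membered ring), through acid-induced acyl shift of the epoxy ketone, or through ionisation at the benzylic carbon with loss of the C2 configuration. The fallback sets out from 3 and returns at 6 without any epoxide. Commercial methyl (2R,3S)-2,3-dihydroxy-3-phenylpropanoate F5 would be silylated (Et3SiCl, imidazole) to methyl (2R,3S)-3-phenyl-2,3-bis[(triethylsilyl)oxy]propanoate F6. This ester would acylate the dianion of 3 as in step 2 to give 2,2-dimethyl-6-{(5R,6S)-2,4-dioxo-6-phenyl-5,6-bis[(triethylsilyl)oxy]hexyl}-4H-1,3-dioxin-4-one F7. Buffered fluoride (HF·pyridine, pyridine) would free 6-[(5R,6S)-5,6-dihydroxy-2,4-dioxo-6-phenylhexyl]-2,2-dimethyl-4H-1,3-dioxin-4-one F8. Mitsunobu cyclodehydration (PPh3, DIAD), in which the acidic diketone enol displaces the activated benzylic hydroxyl with inversion, would then give 6.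

3. Step 2. The dianion may open the epoxide, or acylation by the methyl ester may stall because the product consumes base. The fallback sets out from 4 and returns at 5. Reduction of 4 with iBu2AlH at −78 °C would give (2R,3S)-3-phenyloxirane-2-carbaldehyde F9. Aldol addition of the dianion of 3 would give 6-{4-hydroxy-2-oxo-4-[(2S,3S)-3-phenyloxiran-2-yl]butyl}-2,2-dimethyl-4H-1,3-dioxin-4-one F10 (carbinol epimers, both usable), and Dess–Martin oxidation would give 5.

**Further compounds**

F1 | step 5 | methyl 4-[(2R,3R)-3-hydroxy-4-oxo-2-phenyl-3,4-dihydro-2H-pyran-6-yl]-3-oxobutanoate | O[C@H]1C(=O)C=C(CC(=O)CC(=O)OC)O[C@@H]1c1ccccc1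
F2 | step 5 | (2R,3R)-3,5,7-trihydroxy-2-phenylchroman-4-one | O[C@H]1C(=O)c2c(O)cc(O)cc2O[C@@H]1c1ccccc1
F3 | step 5 | (2R,3R)-7-[(tert-butyldimethylsilyl)oxy]-3,5-dihydroxy-2-phenylchroman-4-one | O[C@H]1C(=O)c2c(O)cc(O[Si](C)(C)C(C)(C)C)cc2O[C@@H]1c1ccccc1
F4 | step 5 | (2R,3R)-7-[(tert-butyldimethylsilyl)oxy]-5-hydroxy-4-oxo-2-phenylchroman-3-yl (2S)-2-methylbutanoate | CC[C@H](C)C(=O)O[C@H]1C(=O)c2c(O)cc(O[Si](C)(C)C(C)(C)C)cc2O[C@@H]1c1ccccc1
F5 | step 3 | methyl (2R,3S)-2,3-dihydroxy-3-phenylpropanoate | COC(=O)[C@H](O)[C@@H](O)c1ccccc1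
F6 | step 3 | methyl (2R,3S)-3-phenyl-2,3-bis[(triethylsilyl)oxy]propanoate | COC(=O)[C@H](O[Si](CC)(CC)CC)[C@@H](O[Si](CC)(CC)CC)c1ccccc1
F7 | step 3 | 2,2-dimethyl-6-{(5R,6S)-2,4-dioxo-6-phenyl-5,6-bis[(triethylsilyl)oxy]hexyl}-4H-1,3-dioxin-4-one | O=C(CC(=O)CC1=CC(=O)OC(C)(C)O1)[C@H](O[Si](CC)(CC)CC)[C@@H](O[Si](CC)(CC)CC)c1ccccc1
F8 | step 3 | 6-[(5R,6S)-5,6-dihydroxy-2,4-dioxo-6-phenylhexyl]-2,2-dimethyl-4H-1,3-dioxin-4-one | O=C(CC(=O)CC1=CC(=O)OC(C)(C)O1)[C@H](O)[C@@H](O)c1ccccc1
F9 | step 2 | (2R,3S)-3-phenyloxirane-2-carbaldehyde | O=C[C@@H]1O[C@H]1c1ccccc1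
F10 | step 2 | 6-{4-hydroxy-2-oxo-4-[(2S,3S)-3-phenyloxiran-2-yl]butyl}-2,2-dimethyl-4H-1,3-dioxin-4-one | OC(CC(=O)CC1=CC(=O)OC(C)(C)O1)[C@@H]1O[C@H]1c1ccccc1
A1 | direct plan | prop-2-en-1-yl (2R,3S)-3-phenyloxirane-2-carboxylate | C=CCOC(=O)[C@@H]1O[C@H]1c1ccccc1
A2 | direct plan | 3,5-bis(benzyloxy)phenol | Oc1cc(OCc2ccccc2)cc(OCc2ccccc2)c1
A3 | direct plan | (2R,3R)-3-[3,5-bis(benzyloxy)phenoxy]-2-{[(2S)-2-methylbutanoyl]oxy}-3-phenylpropanoic acid | CC[C@H](C)C(=O)O[C@@H](C(=O)O)[C@H](Oc1cc(OCc2ccccc2)cc(OCc2ccccc2)c1)c1ccccc1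
A4 | direct plan | (2R,3R)-5,7-bis(benzyloxy)-4-oxo-2-phenylchroman-3-yl (2S)-2-methylbutanoate | CC[C@H](C)C(=O)O[C@H]1C(=O)c2c(OCc3ccccc3)cc(OCc3ccccc3)cc2O[C@@H]1c1ccccc1
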